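With the acyl chain numbered from the ester carbonyl (C1) to the terminal methyl (C28), everything rests on cutting the C11–C12 bond. The key step exploits the unbranched, heteroatom-free methylene chain C2–C28, whose C10–C13 segment can pass through a diyne stage without leaving a trace; the phenyl ring of the benzyl ester, the only ring, is a spectator. Both halves are terminal alkynes, and bromination of the C12 terminus reverses its polarity. A copper-catalysed Cadiot–Chodkiewicz coupling of benzyl undec-10-ynoate with 1-bromoheptadec-1-yne then forges C11–C12 in one operation and delivers the complete C28 skeleton as a 10,12-diyne. A benzyl-sparing hydrogenation completes the route.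

Key step: step 4

Remark: the four building blocks and all reagents are taken as catalogue chemicals; the bromoalkyne and the conjugated diyne are kept cold and away from light, since such compounds can polymerise in the solid state.

Step 1
Reactants: 1 undec-10-ynoic acid; 2 benzyl bromide
Product: 3 benzyl undec-10-ynoate
Conditions: K2CO3, DMF, rt
Reagents that add atoms: none
Why: Carbonate deprotonates only the carboxylic acid and the carboxylate displaces bromide from benzyl bromide in an SN2 O-alkylation (carboxylate benzylation), the terminal alkyne C–H being far too weakly acidic to react.

Step 2
Reactants: 4 1-bromopentadecane; 5 lithium acetylide–ethylenediamine complex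
Product: 6 heptadec-1-yne
Conditions: 5 (1.5 equiv), DMSO–THF, 10 °C to rt
Reagents that add atoms: none
Why: This is the SN2 alkylation of a metal acetylide by a primary alkyl bromide in a dipolar aprotic medium, and a moderate excess of the acetylide together with a temperature at or below room temperature should hold back dialkylation and E2 elimination.

Step 3
Reactants: 6 heptadec-1-yne
Product: 7 1-bromoheptadec-1-yne
Conditions: NBS, AgNO3 (10 mol %), acetone, rt, dark
Reagents that add atoms: N-bromosuccinimide, O=C1CCC(=O)N1Br
Why: In this silver-catalysed electrophilic bromination of a terminal alkyne, monovalent silver from AgNO3 activates the C–H terminus as a silver acetylide that N-bromosuccinimide brominates at the terminal carbon; the saturated chain is inert, and the reaction should be run to full conversion because leftover 6 is hard to separate from 7.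

Step 4
Reactants: 3 benzyl undec-10-ynoate; 7 1-bromoheptadec-1-yne
Product: 9 benzyl octacosa-10,12-diynoate, via copper acetylide of benzyl undec-10-ynoate 8 (not isolated)
Conditions: CuCl (10 mol %), NH2OH·HCl (cat.), 30% aq n-BuNH2, THF, 0 °C to rt, N2, dark; 7 added slowly to 3 (1.2 equiv)
Reagents that add atoms: none
Why: Cadiot–Chodkiewicz coupling: butylamine deprotonates the CuCl-complexed alkyne 3 to the monovalent copper acetylide 8, which adds oxidatively to the C–Br bond of 7 to give a trivalent copper bis(alkynyl) species, and reductive elimination forms the C11–C12 sp–sp bond and returns monovalent copper. The closest known reaction type is exactly this copper-catalysed union of a terminal alkyne with a 1-bromoalkyne; no ring is closed and no stereocentre is created. The selectivity needed is heterocoupling over homocoupling: only 7 carries the electrophilic C–Br terminus and only 3 the acidic C–H, NH2OH·HCl reduces any divalent copper that would start Glaser dimerisation of 3, air is excluded, and 7 is added slowly to a slight excess of 3. A bromide and not an iodide is placed on C12 to limit halogen–copper exchange, the channel that leads to symmetrical diynes. The benzyl ester should be a spectator in cold aqueous amine over the short reaction time, and any homocoupled diyne carries zero or two ester groups, so chromatography should separate it from the monoester 9.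

Step 5
Reactants: 9 benzyl octacosa-10,12-diynoate
Product: 10 benzyl octacosanoate
Conditions: H2 (1 atm), Pd/C (10 wt% Pd), Ph2S (0.01 equiv), THF–EtOAc, rt to 40 °C
Reagents that add atoms: none
Why: Heterogeneous catalytic hydrogenation adds four equivalents of H2 across the two triple bonds, and Pd/C poisoned with Ph2S keeps its activity for alkynes and alkenes while no longer cleaving the benzylic C–O bond of the ester, so the chain should be saturated with the benzyl group in place and without any stereochemical issue.

Compound list
1 | undec-10-ynoic acid | C#CCCCCCCCCC(=O)O | starting material
2 | benzyl bromide | BrCc1ccccc1 | starting material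
3 | benzyl undec-10-ynoate | C#CCCCCCCCCC(=O)OCc1ccccc1 | intermediate
4 | 1-bromopentadecane | CCCCCCCCCCCCCCCBr | starting material
5 | lithium acetylide–ethylenediamine complex | [Li]C#C.NCCN | starting material
6 | heptadec-1-yne | CCCCCCCCCCCCCCCC#C | intermediate
7 | 1-bromoheptadec-1-yne | CCCCCCCCCCCCCCCC#CBr | intermediate
8 | copper acetylide of benzyl undec-10-ynoate (monovalent copper on C11; formed in the flask, not isolated) | [Cu]C#CCCCCCCCCC(=O)OCc1ccccc1 | intermediate
9 | benzyl octacosa-10,12-diynoate | CCCCCCCCCCCCCCCC#CC#CCCCCCCCCC(=O)OCc1ccccc1 | intermediate
10 | benzyl octacosanoate | CCCCCCCCCCCCCCCCCCCCCCCCCCCC(=O)OCc1ccccc1 | target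

Total step count: 5
Longest linear sequence: 4 steps (steps 2, 3, 4 and 5, from 1-bromopentadecane 4); the ester branch (steps 1, 4, 5) is shorter.

Steps most likely to fail

Step 4. Halogen–copper exchange or adventitious oxidation may divert both partners into symmetrical diynes. The two waxy, lipophilic partners may also react sluggishly in the aqueous amine, and long exposure risks slow aminolysis of the benzyl ester. The fallback sets out from 1 and 7 and comes back to the route at 9. The coupling is moved ahead of the esterification. Undec-10-ynoic acid 1, fully dissolved as its ammonium carboxylate in aqueous n-BuNH2/MeOH and used in excess, is coupled with 7 (CuCl, NH2OH·HCl, 0 °C) to give octacosa-10,12-diynoic acid F1. This is the classical way to long-chain diynoic acids; there is no ester to aminolyse, and neutral homocoupled hydrocarbon is removed by acid–base extraction. F1 is then benzylated with benzyl bromide 2 and K2CO3 in DMF to give 9.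

Step 5. Hydrogenolysis of the benzylic C–O bond may compete if the catalyst is under-poisoned, or the reduction may stall at the ene or diene stage if it is over-poisoned, made worse by the waxy product coating the catalyst. The fallback sets out from 9 and comes back to the route at 10. The diyne is hydrogenated exhaustively over unpoisoned Pd/C (H2, THF, 40 °C), which deliberately saturates the chain and cleaves the ester, giving octacosanoic acid F2 and toluene. F2 is then re-benzylated with benzyl bromide 2 and K2CO3 in warm DMF to give 10.

Step 2. E2 elimination of the long-chain bromide in the strongly basic acetylide–diamine medium, or incomplete conversion of the poorly DMSO-soluble bromide, may leave hydrocarbon mixtures that are hard to separate. The fallback sets out from 4 and comes back to the route at 6. Ethynyltrimethylsilane is deprotonated with n-BuLi in THF at −78 °C to lithium (trimethylsilyl)acetylide F3, a less basic, mono-capped C2 nucleophile. F3 is alkylated with 4 in THF/DMPU (−78 °C to rt) to give trimethyl(heptadec-1-yn-1-yl)silane F4. Methanolysis of the C–Si bond (K2CO3 cat., MeOH–THF, rt) then releases 6.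

Further compounds
F1 | step 4 | octacosa-10,12-diynoic acid | CCCCCCCCCCCCCCCC#CC#CCCCCCCCCC(=O)O
F2 | step 5 | octacosanoic acid | CCCCCCCCCCCCCCCCCCCCCCCCCCCC(=O)O
F3 | step 2 | lithium (trimethylsilyl)acetylide | [Li]C#C[Si](C)(C)C
F4 | step 2 | trimethyl(heptadec-1-yn-1-yl)silane | CCCCCCCCCCCCCCCC#C[Si](C)(C)C
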